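**Plan**

1. Numbering: C1 (aryl-bearing), C2, C3 and C4 (CH2) form ring B together with C4a/C8a. Ring A is C4a–C5–C6(OMe)–C7(OH)–C8–C8a.
2. Enabling feature: on ring A the C6 methoxy group and the C4 methylene at C4a are 1,3-related, like OMe-4 and CH3-6 of 4-methoxy-6-methyl-2-pyrone. Ring A is therefore pyrone C6–C5–C4–C3 (= C4a–C5–C6–C7, with Br on C3 standing in for the C7 phenol) plus an ethynyl group on C1 (= C8a, C8).
3. Retrosynthetic cuts, in order: coumarate ester C–O; C7–O (back to C7–Br); C4a–C8a and C7–C8 together; C3–C4; C2–C3; C1–alkyne.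
4. Forward: vanillin is extended to the C1–C2–C3 chain and closed to a γ-lactone (C3–C(=O)–O–CH2–C2). The bromopyrone is attached at C3, and one thermolysis closes ring B and creates ring A with loss of CO2.
5. The lactone keeps the two hydroxymethyl carbons at different oxidation levels and spares the pyrone any hydride. It later opens to a C3 Weinreb amide and a free C2–CH2OH, and only that hydroxyl is acylated.
6. Stereochemistry: C1 comes from a rhodium/chiral bisphosphine conjugate alkynylation, C2 from an oxazolidinone enolate alkylation, and C3 from trans-selective lactone alkylation. No later step touches them.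

Key step: step 12

Abbreviations: Ar = 3-methoxy-4-(triisopropylsilyloxy)phenyl; TIPS = triisopropylsilyl. Tetralins are named with the numbering of line 1.

Assumption: (R)-3,5-xylyl-MeO-BIPHEP is taken to deliver the (S)-configured alkynylation adduct. If the sense of induction is the reverse, the (S)-ligand is used.

**Route**

Step 1
Reactants: 1 vanillin
Product: 2 3-methoxy-4-(triisopropylsilyloxy)benzaldehyde
Conditions: iPr3SiCl, imidazole, DMF, rt
Reagents that add atoms: triisopropylsilyl chloride, CC(C)[Si](Cl)(C(C)C)C(C)C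
Why: Imidazole-promoted silyl ether formation caps the only acidic OH with a group that should tolerate amide bases, hydrides, mild acid, 190 °C and palladium catalysis, yet falls to fluoride at the end without harm to a cinnamate ester.

Step 2
Reactants: 2 3-methoxy-4-(triisopropylsilyloxy)benzaldehyde; 3 Meldrum's acid
Product: 4 5-[3-methoxy-4-(triisopropylsilyloxy)benzylidene]-2,2-dimethyl-1,3-dioxane-4,6-dione
Conditions: piperidine (cat.), AcOH (cat.), toluene, 4 Å sieves, rt
Reagents that add atoms: none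
Why: Knoevenagel condensation of a non-enolisable aldehyde with the very acidic Meldrum's acid gives a doubly activated acceptor whose electrophilicity offsets the donor character of the aryl ring.

Step 3
Reactants: 4 arylidene Meldrum's acid; 5 trimethylsilylacetylene
Product: 6 5-[(1S)-1-Ar-3-(trimethylsilyl)prop-2-yn-1-yl]-2,2-dimethyl-1,3-dioxane-4,6-dione
Conditions: Rh(acac)(C2H4)2 (5 mol %), (R)-3,5-xylyl-MeO-BIPHEP (6 mol %), 5 (excess), ClCH2CH2Cl, rt
Reagents that add atoms: none
Why: Rhodium-catalysed enantioselective conjugate alkynylation is established for 5-benzylidene Meldrum's acids with this alkyne; the chiral bisphosphine on the alkynylrhodium species selects the alkene face and so sets C1, while the silyl group holds back alkyne dimerisation.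

Step 4
Reactants: 6 alkynylated Meldrum's acid
Product: 7 (3S)-3-Ar-5-(trimethylsilyl)pent-4-ynoic acid
Conditions: DMF/H2O (10:1), 100 °C
Reagents that add atoms: water, O
Why: Hydrolytic ring opening and malonic acid decarboxylation, standard for 5-monosubstituted Meldrum's acids, leaves C2 as a CH2 next to the acid and does not involve C1.

Step 5
Reactants: 7 (3S)-3-Ar-5-(trimethylsilyl)pent-4-ynoic acid; 8 (S)-4-benzyl-2-oxazolidinone
Product: 10 (4S)-4-benzyl-3-[(3S)-3-Ar-5-(trimethylsilyl)pent-4-ynoyl]oxazolidin-2-one, via mixed pivalic anhydride 9 (not isolated)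
Conditions: tBuCOCl, Et3N, THF, −20 °C; then LiCl, 8, −20 °C to rt
Reagents that add atoms: pivaloyl chloride, CC(C)(C)C(=O)Cl (pivaloyl group of 9 only)
Why: Mixed-anhydride N-acylation under LiCl/Et3N needs no strong base, so the benzylic propargylic C1–H is safe, and any minor C1 enantiomer becomes a diastereomer that can be removed here.

Step 6
Reactants: 10 N-acyl oxazolidinone; 11 tert-butyl bromoacetate
Product: 12 tert-butyl (3S,4S)-4-Ar-3-{[(4S)-4-benzyl-2-oxooxazolidin-3-yl]carbonyl}-6-(trimethylsilyl)hex-5-ynoate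
Conditions: NaN(SiMe3)2, THF, −78 °C; then 11, −78 to −40 °C
Reagents that add atoms: none
Why: In this Evans asymmetric alkylation the chelated (Z)-sodium enolate is attacked by the reactive bromoacetate on the face away from the benzyl group of the (S)-auxiliary, which sets C2 under reagent control in the sense that becomes 1,2-trans in ring B.

Step 7
Reactants: 12 alkylated imide
Product: 14 (4S)-4-[(1S)-1-Ar-3-(trimethylsilyl)prop-2-yn-1-yl]dihydrofuran-2(3H)-one, via hydroxy tert-butyl ester 13 (not isolated)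
Conditions: LiBH4, MeOH (1 equiv), Et2O, 0 °C; work-up; then p-TsOH·H2O (10 mol %), toluene, 80 °C
Reagents that add atoms: none
Why: Reductive auxiliary removal with LiBH4 takes the activated imide carbonyl and spares the tert-butyl ester, and acid-catalysed lactonisation of the γ-hydroxy ester then gives the β-substituted butyrolactone without touching C1 or C2.

Step 8
Reactants: 15 4-methoxy-6-methyl-2H-pyran-2-one
Product: 16 3-bromo-4-methoxy-6-methyl-2H-pyran-2-one
Conditions: NBS, MeCN, rt, dark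
Reagents that add atoms: N-bromosuccinimide, O=C1CCC(=O)N1Br
Why: Electrophilic bromination goes to C3, the nucleophilic α-carbon of the push–pull enol ether, as is usual for 4-alkoxy-2-pyrones.

Step 9
Reactants: 16 3-bromo-4-methoxy-6-methyl-2H-pyran-2-one
Product: 17 3-bromo-6-(bromomethyl)-4-methoxy-2H-pyran-2-one
Conditions: NBS, AIBN (cat.), PhCF3, reflux
Reagents that add atoms: N-bromosuccinimide, O=C1CCC(=O)N1Br
Why: Wohl–Ziegler radical bromination attacks the only allylic-type C–H bonds, those of the 6-methyl group, since ring position C3 is already blocked.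

Step 10
Reactants: 14 β-substituted butyrolactone; 17 3-bromo-6-(bromomethyl)-4-methoxy-2H-pyran-2-one
Product: 18 (3R,4R)-3-[(3-bromo-4-methoxy-2-oxo-2H-pyran-6-yl)methyl]-4-[(1S)-1-Ar-3-(trimethylsilyl)prop-2-yn-1-yl]dihydrofuran-2(3H)-one
Conditions: LiN(SiMe3)2 (1.05 equiv), THF, −78 °C; then 17, THF/DMPU, −78 to −40 °C
Reagents that add atoms: none
Why: Alkylation of a β-substituted γ-butyrolactone enolate with a benzylic-type bromide, the standard entry to trans-dibenzylbutyrolactone lignans, occurs anti to the bulky C2 substituent and sets C3 trans to C2, while the silyl cap keeps the alkyne C–H out of the acid–base balance.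

Step 11
Reactants: 18 silylalkyne lactone
Product: 19 (3R,4R)-3-[(3-bromo-4-methoxy-2-oxo-2H-pyran-6-yl)methyl]-4-[(1R)-1-Ar-prop-2-yn-1-yl]dihydrofuran-2(3H)-one (unchanged geometry at C1; only the CIP descriptor changes)
Conditions: AgNO3 (10 mol %), acetone/H2O, rt
Reagents that add atoms: none
Why: Silver-catalysed protiodesilylation is selective for the C(sp)–SiMe3 bond and leaves the aryl TIPS ether, the lactone and the base-sensitive pyrone alone, which carbonate/methanol or fluoride would not guarantee.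

Step 12
Reactants: 19 alkyne-tethered 3-bromo-4-methoxy-2-pyrone
Product: 21 (1S,2R,3R)-1-Ar-7-bromo-6-methoxytetralin trans-fused at C2/C3 to the γ-lactone C3–C(=O)–O–CH2–C2 [(3aR,4S,9aR)-4-Ar-6-bromo-7-methoxy-3a,4,9,9a-tetrahydronaphtho[2,3-c]furan-1(3H)-one], via bridged oxabicyclooctadienone 20 (not isolated)
Conditions: o-C6H4Cl2 (0.01 M), BHT (0.1 equiv), argon, sealed tube, 190 °C
Reagents that add atoms: none
Why: The terminal alkyne adds suprafacially across pyrone C3 and C6 in a concerted intramolecular [4+2] cycloaddition to give the 2-oxabicyclo[2.2.2]octadienone 20, which at this temperature loses CO2 at once by retro-[4+2] and leaves the benzene ring. The closest known reaction type is the intramolecular 2-pyrone–alkyne Diels–Alder reaction with decarboxylative aromatisation, documented also for 3-bromo-2-pyrones, whose halogen lowers the LUMO enough for unactivated π-systems. Ring B closes as a six-membered carbocycle because the tether C4–C3–C2–C1 joins the diene terminus C6 (future C4a) to the inner alkyne carbon (future C8a), and ring A closes through the two new σ-bonds C4a–C8a and C7–C8 and turns aromatic when the O–C(=O) bridge leaves. No lasting stereocentre is made: the two bridgehead centres of 20 may form as either diastereomer and both vanish with CO2, while C1, C2 and C3 are spectators under neutral, base-free conditions. The selectivity needed is regiochemical and the short tether secures it, since only the fused mode is geometrically possible, so OMe ends on C6 and Br on C7. The trans-lactone holds both arms gauche in its diequatorial conformer and removes one rotor, which should offset the strain of the trans-fused product, and high dilution with BHT holds back bimolecular pyrone reactions and radical loss of bromine.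

Step 13
Reactants: 21 bromotetralin lactone
Product: 22 (1S,2R,3R)-1-Ar-7-bromo-2-(hydroxymethyl)-N,6-dimethoxy-N-methyltetralin-3-carboxamide
Conditions: MeNH(OMe)·HCl, AlMe3, CH2Cl2, 0 °C to rt
Reagents that add atoms: N,O-dimethylhydroxylamine hydrochloride, CNOC.Cl
Why: Weinreb aminolysis of the lactone with the aluminium amide is helped by release of trans-fusion strain, is too weakly basic to epimerise C3, and frees only the C2 hydroxymethyl while C3 keeps the acid oxidation level.

Step 14
Reactants: 23 p-coumaric acid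
Product: 25 (E)-3-[4-(triisopropylsilyloxy)phenyl]prop-2-enoic acid, via bis-TIPS ether ester 24 (not isolated)
Conditions: iPr3SiCl (2.2 equiv), imidazole, DMF, rt; then K2CO3, THF/MeOH/H2O, rt; 1 M HCl
Reagents that add atoms: triisopropylsilyl chloride, CC(C)[Si](Cl)(C(C)C)C(C)C
Why: Exhaustive silylation followed by selective carbonate hydrolysis of the far more labile silyl ester is the usual way to O-silyl hydroxycinnamic acids.

Step 15
Reactants: 22 hydroxy Weinreb amide; 25 O-TIPS p-coumaric acid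
Product: 26 [(1S,2R,3R)-1-Ar-7-bromo-6-methoxy-3-(N-methoxy-N-methylcarbamoyl)tetralin-2-yl]methyl (E)-3-[4-(triisopropylsilyloxy)phenyl]prop-2-enoate
Conditions: EDC·HCl, DMAP (cat.), CH2Cl2, 0 °C to rt
Reagents that add atoms: none
Why: Steglich-type carbodiimide/DMAP esterification meets a single free hydroxyl group, so the site of the coumarate is fixed by construction and the E geometry is kept.

Step 16
Reactants: 26 bromo ester
Product: 28 C7 phenol of 26 [(1S,2R,3R)-configured 7-hydroxy-6-methoxy analogue], via C7 pinacol boronate 27 (not isolated)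
Conditions: B2pin2, Pd(dppf)Cl2 (5 mol %), KOAc, 1,4-dioxane, 90 °C; then 30% H2O2, THF/pH 7 phosphate buffer, 0 °C to rt
Reagents that add atoms: hydrogen peroxide, OO (phenol oxygen of 28); bis(pinacolato)diboron, CC1(C)OB(OC1(C)C)B1OC(C)(C)C(C)(C)O1 (boryl group of 27 only)
Why: Miyaura borylation with the weak base KOAc followed by buffered peroxide oxidation of the C–B bond (1,2-aryl shift to oxygen) places the phenol exactly where bromine stood and is compatible with the ester, the Weinreb amide and the silyl ethers.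

Step 17
Reactants: 28 phenolic Weinreb amide
Product: 29 [(1S,2R,3R)-1-Ar-3-formyl-7-hydroxy-6-methoxytetralin-2-yl]methyl (E)-3-[4-(triisopropylsilyloxy)phenyl]prop-2-enoate
Conditions: Cp2Zr(H)Cl (3 equiv), THF, rt, short contact; aqueous work-up
Reagents that add atoms: none
Why: Amide reduction with the Schwartz reagent gives a zirconated hemiaminal that collapses to the aldehyde only on work-up and is known to be much faster for tertiary and Weinreb amides than for esters, so the cinnamate should survive, with one equivalent being spent on the phenol.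

Step 18
Reactants: 29 aldehyde
Product: 30 [(1S,2R,3R)-1-Ar-7-hydroxy-3-(hydroxymethyl)-6-methoxytetralin-2-yl]methyl (E)-3-[4-(triisopropylsilyloxy)phenyl]prop-2-enoate
Conditions: NaBH4, THF/EtOH, −20 °C; AcOH quench
Reagents that add atoms: none
Why: Borohydride reduction takes the aldehyde chemoselectively over the conjugated ester at low temperature, and C3 is not at risk because its substituent is already equatorial and thus in the favoured configuration.

Step 19
Reactants: 30 bis-TIPS ether
Product: 31 [(1S,2R,3R)-7-hydroxy-1-(4-hydroxy-3-methoxyphenyl)-3-(hydroxymethyl)-6-methoxy-1,2,3,4-tetrahydronaphthalen-2-yl]methyl (E)-3-(4-hydroxyphenyl)prop-2-enoate (CNP0403384.1)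
Conditions: Bu4NF, AcOH (1:1), THF, 0 °C
Reagents that add atoms: none
Why: Fluoride cleaves aryl silyl ethers rapidly, and the acetic acid buffer keeps phenoxide and alkoxide basicity low, so neither ester cleavage nor acyl migration to the C3 hydroxymethyl should intervene.

**Compound list**

1 | vanillin | COc1cc(C=O)ccc1O | starting material
2 | 3-methoxy-4-(triisopropylsilyloxy)benzaldehyde | COc1cc(C=O)ccc1O[Si](C(C)C)(C(C)C)C(C)C | intermediate
3 | Meldrum's acid | CC1(C)OC(=O)CC(=O)O1 | starting material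
4 | 5-[3-methoxy-4-(triisopropylsilyloxy)benzylidene]-2,2-dimethyl-1,3-dioxane-4,6-dione | COc1cc(C=C2C(=O)OC(C)(C)OC2=O)ccc1O[Si](C(C)C)(C(C)C)C(C)C | intermediate
5 | trimethylsilylacetylene | C#C[Si](C)(C)C | starting material
6 | 5-[(1S)-1-Ar-3-(trimethylsilyl)prop-2-yn-1-yl]-2,2-dimethyl-1,3-dioxane-4,6-dione | CC1(C)OC(=O)C(C(=O)O1)[C@H](C#C[Si](C)(C)C)c1ccc(O[Si](C(C)C)(C(C)C)C(C)C)c(OC)c1 | intermediate
7 | (3S)-3-Ar-5-(trimethylsilyl)pent-4-ynoic acid | OC(=O)C[C@H](C#C[Si](C)(C)C)c1ccc(O[Si](C(C)C)(C(C)C)C(C)C)c(OC)c1 | intermediate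
8 | (S)-4-benzyl-2-oxazolidinone | O=C1OC[C@H](Cc2ccccc2)N1 | starting material
9 | mixed pivalic anhydride of 7 | CC(C)(C)C(=O)OC(=O)C[C@H](C#C[Si](C)(C)C)c1ccc(O[Si](C(C)C)(C(C)C)C(C)C)c(OC)c1 | intermediate
10 | (4S)-4-benzyl-3-[(3S)-3-Ar-5-(trimethylsilyl)pent-4-ynoyl]oxazolidin-2-one | O=C(C[C@H](C#C[Si](C)(C)C)c1ccc(O[Si](C(C)C)(C(C)C)C(C)C)c(OC)c1)N1[C@@H](Cc2ccccc2)COC1=O | intermediate
11 | tert-butyl bromoacetate | CC(C)(C)OC(=O)CBr | starting material
12 | tert-butyl (3S,4S)-4-Ar-3-{[(4S)-4-benzyl-2-oxooxazolidin-3-yl]carbonyl}-6-(trimethylsilyl)hex-5-ynoate | CC(C)(C)OC(=O)C[C@H](C(=O)N1[C@@H](Cc2ccccc2)COC1=O)[C@H](C#C[Si](C)(C)C)c1ccc(O[Si](C(C)C)(C(C)C)C(C)C)c(OC)c1 | intermediate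
13 | tert-butyl (3S,4S)-4-Ar-3-(hydroxymethyl)-6-(trimethylsilyl)hex-5-ynoate | CC(C)(C)OC(=O)C[C@H](CO)[C@H](C#C[Si](C)(C)C)c1ccc(O[Si](C(C)C)(C(C)C)C(C)C)c(OC)c1 | intermediate
14 | (4S)-4-[(1S)-1-Ar-3-(trimethylsilyl)prop-2-yn-1-yl]dihydrofuran-2(3H)-one | O=C1C[C@@H]([C@H](C#C[Si](C)(C)C)c2ccc(O[Si](C(C)C)(C(C)C)C(C)C)c(OC)c2)CO1 | intermediate
15 | 4-methoxy-6-methyl-2H-pyran-2-one | COc1cc(C)oc(=O)c1 | starting material
16 | 3-bromo-4-methoxy-6-methyl-2H-pyran-2-one | COc1cc(C)oc(=O)c1Br | intermediate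
17 | 3-bromo-6-(bromomethyl)-4-methoxy-2H-pyran-2-one | COc1cc(CBr)oc(=O)c1Br | intermediate
18 | (3R,4R)-3-[(3-bromo-4-methoxy-2-oxo-2H-pyran-6-yl)methyl]-4-[(1S)-1-Ar-3-(trimethylsilyl)prop-2-yn-1-yl]dihydrofuran-2(3H)-one | COc1cc(C[C@H]2C(=O)OC[C@@H]2[C@H](C#C[Si](C)(C)C)c2ccc(O[Si](C(C)C)(C(C)C)C(C)C)c(OC)c2)oc(=O)c1Br | intermediate
19 | (3R,4R)-3-[(3-bromo-4-methoxy-2-oxo-2H-pyran-6-yl)methyl]-4-[(1R)-1-Ar-prop-2-yn-1-yl]dihydrofuran-2(3H)-one (key-step precursor) | COc1cc(C[C@H]2C(=O)OC[C@@H]2[C@H](C#C)c2ccc(O[Si](C(C)C)(C(C)C)C(C)C)c(OC)c2)oc(=O)c1Br | intermediate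
20 | bridged 2-oxabicyclo[2.2.2]octa-5,7-dien-3-one cycloadduct of 19 (either bridgehead diastereomer; both converge) | BrC12C=C3[C@H](c4ccc(O[Si](C(C)C)(C(C)C)C(C)C)c(OC)c4)[C@H]4COC(=O)[C@@H]4CC3(OC1=O)C=C2OC | intermediate
21 | (3aR,4S,9aR)-4-Ar-6-bromo-7-methoxy-3a,4,9,9a-tetrahydronaphtho[2,3-c]furan-1(3H)-one (key-step product; tetralin descriptors 1S,2R,3R) | CC(C)[Si](C(C)C)(C(C)C)Oc1ccc([C@H]2c3cc(Br)c(OC)cc3C[C@H]3C(=O)OC[C@H]23)cc1OC | intermediate
22 | (1S,2R,3R)-1-Ar-7-bromo-2-(hydroxymethyl)-N,6-dimethoxy-N-methyltetralin-3-carboxamide | CC(C)[Si](C(C)C)(C(C)C)Oc1ccc([C@H]2c3cc(Br)c(OC)cc3C[C@@H](C(=O)N(C)OC)[C@@H]2CO)cc1OC | intermediate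
23 | p-coumaric acid | O=C(O)/C=C/c1ccc(O)cc1 | starting material
24 | triisopropylsilyl (E)-3-[4-(triisopropylsilyloxy)phenyl]prop-2-enoate | CC(C)[Si](C(C)C)(C(C)C)OC(=O)/C=C/c1ccc(O[Si](C(C)C)(C(C)C)C(C)C)cc1 | intermediate
25 | (E)-3-[4-(triisopropylsilyloxy)phenyl]prop-2-enoic acid | O=C(O)/C=C/c1ccc(O[Si](C(C)C)(C(C)C)C(C)C)cc1 | intermediate
26 | C2-CH2 O-(4-TIPSO-cinnamate) of 22 | CC(C)[Si](C(C)C)(C(C)C)Oc1ccc([C@H]2c3cc(Br)c(OC)cc3C[C@@H](C(=O)N(C)OC)[C@@H]2COC(=O)/C=C/c2ccc(O[Si](C(C)C)(C(C)C)C(C)C)cc2)cc1OC | intermediate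
27 | C7 pinacol boronate corresponding to 26 | CC(C)[Si](C(C)C)(C(C)C)Oc1ccc([C@H]2c3cc(B4OC(C)(C)C(C)(C)O4)c(OC)cc3C[C@@H](C(=O)N(C)OC)[C@@H]2COC(=O)/C=C/c2ccc(O[Si](C(C)C)(C(C)C)C(C)C)cc2)cc1OC | intermediate
28 | C7 phenol corresponding to 26 | CC(C)[Si](C(C)C)(C(C)C)Oc1ccc([C@H]2c3cc(O)c(OC)cc3C[C@@H](C(=O)N(C)OC)[C@@H]2COC(=O)/C=C/c2ccc(O[Si](C(C)C)(C(C)C)C(C)C)cc2)cc1OC | intermediate
29 | C3 carbaldehyde (1S,2R,3R) | CC(C)[Si](C(C)C)(C(C)C)Oc1ccc([C@H]2c3cc(O)c(OC)cc3C[C@@H](C=O)[C@@H]2COC(=O)/C=C/c2ccc(O[Si](C(C)C)(C(C)C)C(C)C)cc2)cc1OC | intermediate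
30 | bis-TIPS ether of the target (1S,2R,3R) | CC(C)[Si](C(C)C)(C(C)C)Oc1ccc([C@H]2c3cc(O)c(OC)cc3C[C@@H](CO)[C@@H]2COC(=O)/C=C/c2ccc(O[Si](C(C)C)(C(C)C)C(C)C)cc2)cc1OC | intermediate
31 | CNP0403384.1, (1S,2R,3R) | COc1cc([C@H]2c3cc(O)c(OC)cc3C[C@@H](CO)[C@@H]2COC(=O)/C=C/c2ccc(O)cc2)ccc1O | target

**Step count and risks**

Total step count: 19. Longest linear sequence: 16 steps (1–7, 10–13, 15–19).

Steps most likely to fail:

**Step 12.**
- What may go wrong: the cycloaddition may be too slow, because an unactivated alkyne meets a donor-substituted pyrone and the trans ring fusion adds strain to the transition state. Prolonged heating could then erode the pyrone or epimerise C3 towards the cis-fused lactone.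
- Fallback: the tether is freed before the ring closure.
  - Setting out from 19, low-temperature aminolysis with the reagent from AlMe3 and MeNH(OMe)·HCl gives the open-chain hydroxy Weinreb amide F1. The reagent should prefer the saturated lactone carbonyl to the cross-conjugated, vinylogous-carbonate carbonyl of the pyrone.
  - Et3SiCl/imidazole converts F1 into the triethylsilyl ether F2.
  - Thermolysis in o-C6H4Cl2 then passes through the bridged cycloadduct F3 to the strain-free bromotetralin silyl ether F4. All three substituents can sit equatorially in a chair-like transition state.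
  - AcOH/THF/H2O removes the triethylsilyl group, and the sequence comes back to the route at 22.

**Step 10.**
- What may go wrong: proton transfer from the acidic bromomethyl group (or from the C4 methylene of the product) to the strongly basic lithium enolate, or addition of the enolate to the pyrone ring, could outrun the SN2 displacement.
- Fallback: the hard enolate is replaced by a stabilised one.
  - Setting out from 14, LiN(SiMe3)2 (2 equiv) and Boc2O give the α-tert-butoxycarbonyl lactone F5.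
  - The soft enolate of F5 (K2CO3, acetone) is alkylated by 17, anti to the C2 substituent, to give the quaternary lactone ester F6.
  - CF3CO2H cleaves the tert-butyl ester to the lactone acid F7.
  - Heating F7 in toluene brings about decarboxylation, and a catalytic amount of DBU equilibrates C3 to the favoured trans arrangement. This rejoins the route at 18.

**Step 17.**
- What may go wrong: chemoselectivity may be lost, because the excess hydride reagent needed for the phenol could also attack the cinnamate, or the hindered amide could react sluggishly.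
- Fallback: the two hydroxymethyl groups are told apart by sterics and not by oxidation level.
  - Setting out from 21, LiBH4 in THF gives the bromo diol F8.
  - iPr3SiCl/imidazole at low temperature should silylate the less hindered C3 hydroxymethyl (the C2 one is flanked by the C1 aryl group) to give the mono-TIPS ether F9.
  - Carbodiimide coupling with 25 gives the ester F10.
  - Miyaura borylation gives the pinacol boronate F11, and buffered H2O2 gives the phenol F12.
  - HF·pyridine in THF removes all three silyl groups and arrives at 31.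

**Further compounds**

F1 | step 12 | (2R,3R,4R)-4-Ar-2-[(3-bromo-4-methoxy-2-oxo-2H-pyran-6-yl)methyl]-3-(hydroxymethyl)-N-methoxy-N-methylhex-5-ynamide | COc1cc(C[C@@H](C(=O)N(C)OC)[C@H](CO)[C@H](C#C)c2ccc(O[Si](C(C)C)(C(C)C)C(C)C)c(OC)c2)oc(=O)c1Br
F2 | step 12 | triethylsilyl ether of F1 | COc1cc(C[C@@H](C(=O)N(C)OC)[C@H](CO[Si](CC)(CC)CC)[C@H](C#C)c2ccc(O[Si](C(C)C)(C(C)C)C(C)C)c(OC)c2)oc(=O)c1Br
F3 | step 12 | bridged 2-oxabicyclo[2.2.2]octadienone cycloadduct of F2 (either bridgehead diastereomer) | BrC12C=C3[C@H](c4ccc(O[Si](C(C)C)(C(C)C)C(C)C)c(OC)c4)[C@@H](CO[Si](CC)(CC)CC)[C@H](C(=O)N(C)OC)CC3(OC1=O)C=C2OC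
F4 | step 12 | (1S,2R,3R)-1-Ar-7-bromo-N,6-dimethoxy-N-methyl-2-[(triethylsilyloxy)methyl]tetralin-3-carboxamide | CC(C)[Si](C(C)C)(C(C)C)Oc1ccc([C@H]2c3cc(Br)c(OC)cc3C[C@@H](C(=O)N(C)OC)[C@@H]2CO[Si](CC)(CC)CC)cc1OC
F5 | step 10 | tert-butyl (4R)-4-[(1S)-1-Ar-3-(trimethylsilyl)prop-2-yn-1-yl]-2-oxotetrahydrofuran-3-carboxylate (C3 epimers) | CC(C)(C)OC(=O)C1C(=O)OC[C@@H]1[C@H](C#C[Si](C)(C)C)c1ccc(O[Si](C(C)C)(C(C)C)C(C)C)c(OC)c1
F6 | step 10 | F5 alkylated at C3 with the pyronylmethyl group trans to the C4 substituent | COc1cc(C[C@@]2(C(=O)OC(C)(C)C)C(=O)OC[C@@H]2[C@H](C#C[Si](C)(C)C)c2ccc(O[Si](C(C)C)(C(C)C)C(C)C)c(OC)c2)oc(=O)c1Br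
F7 | step 10 | carboxylic acid from F6 | COc1cc(C[C@@]2(C(=O)O)C(=O)OC[C@@H]2[C@H](C#C[Si](C)(C)C)c2ccc(O[Si](C(C)C)(C(C)C)C(C)C)c(OC)c2)oc(=O)c1Br
F8 | step 17 | [(1S,2R,3R)-1-Ar-7-bromo-6-methoxytetralin-2,3-diyl]dimethanol | CC(C)[Si](C(C)C)(C(C)C)Oc1ccc([C@H]2c3cc(Br)c(OC)cc3C[C@@H](CO)[C@@H]2CO)cc1OC
F9 | step 17 | C3-CH2 O-TIPS ether of F8 | CC(C)[Si](C(C)C)(C(C)C)Oc1ccc([C@H]2c3cc(Br)c(OC)cc3C[C@@H](CO[Si](C(C)C)(C(C)C)C(C)C)[C@@H]2CO)cc1OC
F10 | step 17 | C2-CH2 O-(4-TIPSO-cinnamate) of F9 | CC(C)[Si](C(C)C)(C(C)C)Oc1ccc([C@H]2c3cc(Br)c(OC)cc3C[C@@H](CO[Si](C(C)C)(C(C)C)C(C)C)[C@@H]2COC(=O)/C=C/c2ccc(O[Si](C(C)C)(C(C)C)C(C)C)cc2)cc1OC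
F11 | step 17 | C7 pinacol boronate corresponding to F10 | CC(C)[Si](C(C)C)(C(C)C)Oc1ccc([C@H]2c3cc(B4OC(C)(C)C(C)(C)O4)c(OC)cc3C[C@@H](CO[Si](C(C)C)(C(C)C)C(C)C)[C@@H]2COC(=O)/C=C/c2ccc(O[Si](C(C)C)(C(C)C)C(C)C)cc2)cc1OC
F12 | step 17 | C7 phenol corresponding to F10 | CC(C)[Si](C(C)C)(C(C)C)Oc1ccc([C@H]2c3cc(O)c(OC)cc3C[C@@H](CO[Si](C(C)C)(C(C)C)C(C)C)[C@@H]2COC(=O)/C=C/c2ccc(O[Si](C(C)C)(C(C)C)C(C)C)cc2)cc1OC
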